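**Assumption:** atoms carry labdane numbers (C1–C20); α/β refer to the usual labdane drawing with the C20 methylene on the β-face. Chirality comes from (S)-carvone.

## Retrosynthetic overview

1. Target ⇐ borohydride reduction of a 6-keto spiro lactol; the spiro tetrahydrofuran comes from intramolecular oxa-Michael addition of the C9 tertiary alcohol to a γ-hydroxybutenolide (2-silylfuran + singlet oxygen).
2. C11–C12 ⇐ Cu-catalysed opening of a 9α,11-epoxide (from the C9 ketone) by a furylmethyl Grignard fragment made from furan-3-carboxylic acid.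
3. Tricyclic keto lactone ⇐ ring A by bridging lactone-enolate alkylation; δ-lactone ring and C5 by the key intramolecular vinylogous (1,6) Michael addition of a tethered propanoate to a 6,6-disubstituted cyclohexa-2,4-dienone.
4. Dienone ⇐ (S)-carvone: two α'-alkylations set C10, then the isopropenyl group is excised (ozonolysis, Criegee rearrangement, elimination).
5. Ring order: B (carvone) → δ-lactone → A → spiro tetrahydrofuran → γ-lactone.

## Route

**Step 1**
Reactants: 1 (S)-(+)-carvone
Product: 2 trans-6-(3-chloropropyl)carvone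
Conditions: LiN(iPr)2, THF, −78 °C; ICH2CH2CH2Cl, DMPU, −78 → −20 °C
Reagents that add atoms: 1-chloro-3-iodopropane, ClCCCI
Why: Kinetic α'-enolate alkylation (SN2 at the iodide terminus) installs C1–C3 trans to the isopropenyl group; this centre is re-enolized in step 2, so its configuration does not matter.

**Step 2**
Reactants: 2 trans-6-(3-chloropropyl)carvone
Product: 4 quaternary keto propanoate, via lithium aldolate 3 (not isolated)
Conditions: LiN(iPr)2, THF, −78 °C; CH2O (gas from cracked paraformaldehyde), −78 °C; EtCOCl, −78 → 0 °C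
Reagents that add atoms: formaldehyde, C=O; propanoyl chloride, CCC(Cl)=O
Why: Aldol addition of the tetrasubstituted lithium enolate to formaldehyde occurs anti to the neighbouring isopropenyl group, which sets the C10 quaternary centre (C20 trans to isopropenyl), and O-acylation of the aldolate blocks retro-aldol cleavage and installs the Michael donor.

**Step 3**
Reactants: 4 quaternary keto propanoate
Product: 6 C5 acetate, via methoxy hydroperoxide 5 (not isolated)
Conditions: O3, CH2Cl2–MeOH, −78 °C; then Ac2O, Et3N, DMAP (cat.), 0 → 25 °C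
Reagents that add atoms: ozone, [O-][O+]=O; methanol, CO
Why: Ozonolysis cleaves the electron-rich isopropenyl alkene in preference to the conjugated enone, and Criegee rearrangement of the derived peracetate turns the C5–C bond into C5–OAc with retention.

**Step 4**
Reactants: 6 C5 acetate
Product: 7 cyclohexa-2,4-dienone
Conditions: DBU, toluene, 25 → 50 °C
Reagents that add atoms: none
Why: Vinylogous E1cB elimination (γ-deprotonation of the enone, loss of the δ-acetate) gives the linearly conjugated dienone, which cannot aromatize because C10 is quaternary.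

**Step 5** (key ring closure)
Reactants: 7 cyclohexa-2,4-dienone
Product: 9 bicyclic lactone silyl dienol ether, via potassium dienolate 8 (not isolated)
Conditions: KN(SiMe3)2, THF, −78 → −40 °C; tBuMe2SiCl, −78 → 0 °C
Reagents that add atoms: tert-butyldimethylsilyl chloride, CC(C)(C)[Si](C)(C)Cl
Why: Intramolecular vinylogous Michael (1,6-conjugate) addition of the propanoate enolate to the dienone δ-carbon (6-exo-trig) closes the δ-lactone; the three-atom tether on the β-face of C10 can only reach the same face of C5, so the cis-fused lactone and 5α-H are set, and the dienolate is trapped as its silyl dienol ether.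

**Step 6**
Reactants: 9 bicyclic lactone silyl dienol ether
Product: 11 tricyclic enone lactone, via tricyclic silyl dienol ether 10 (not isolated)
Conditions: LiN(iPr)2, THF–DMPU, −78 °C; NaI (cat.), −78 → 25 °C; then 1 M HCl, THF, 25 °C
Reagents that add atoms: none
Why: Intramolecular C-alkylation of the lactone enolate (6-exo-tet) closes ring A across the lactone, so only the face of C4 facing the C1–C3 chain can bond and the C4 quaternary centre forms as one diastereomer (methyl α); acid hydrolysis of the silyl dienol ether returns the conjugated enone.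

**Step 7**
Reactants: 11 tricyclic enone lactone
Product: 12 ene-dione lactone
Conditions: tBuOOH, Pd(OH)2 on carbon (cat.), K2CO3 (cat.), CH2Cl2, 25 °C
Reagents that add atoms: tert-butyl hydroperoxide, CC(C)(C)OO
Why: Pd-catalysed allylic oxidation with tert-butyl hydroperoxide converts the γ-methylene (C6) of the enone into a carbonyl.

**Step 8**
Reactants: 12 ene-dione lactone
Product: 13 saturated 6,9-dione
Conditions: H2 (1 atm), Pd on carbon, EtOAc, 25 °C; then DBU (cat.), CH2Cl2, 25 °C
Reagents that add atoms: none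
Why: Catalytic hydrogenation saturates the electron-poor alkene, and base equilibration through the C9 enolate places the C8 methyl equatorial (8α), away from the axial C20 methylene.

**Step 9**
Reactants: 13 saturated 6,9-dione
Product: 14 C6 mono-ketal
Conditions: Me3SiOCH2CH2OSiMe3, Me3SiOTf (cat.), CH2Cl2, −78 → −20 °C
Reagents that add atoms: 1,2-bis(trimethylsilyloxy)ethane, C[Si](C)(C)OCCO[Si](C)(C)C
Why: Noyori ketalization under kinetic control should protect the C6 ketone, while the C9 ketone, flanked by quaternary C10 and the C8 methine, stays free.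

**Step 10**
Reactants: 14 C6 mono-ketal
Product: 15 9α,11-epoxide
Conditions: Me3S(O)I, NaH, DMSO, 25 → 50 °C
Reagents that add atoms: trimethylsulfoxonium iodide, C[S+](C)(C)=O.[I-]
Why: Corey–Chaykovsky epoxidation with the sulfoxonium ylide is reversible at the betaine stage, so the equatorial (β) C9–C11 bond is formed and the oxygen ends up axial on the α-face.

**Step 11**
Reactants: 16 furan-3-carboxylic acid
Product: 17 2-(trimethylsilyl)furan-3-carboxylic acid
Conditions: LiN(iPr)2 (2.2 equiv), THF, −78 °C; Me3SiCl; aq. HCl work-up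
Reagents that add atoms: chlorotrimethylsilane, C[Si](C)(C)Cl
Why: Carboxylate-directed ortho-lithiation at C2 of the furan followed by C-silylation; the silyl ester formed alongside is hydrolysed on work-up.

**Step 12**
Reactants: 17 2-(trimethylsilyl)furan-3-carboxylic acid
Product: 18 [2-(trimethylsilyl)furan-3-yl]methanol
Conditions: LiAlH4, Et2O, 0 → 25 °C
Reagents that add atoms: none
Why: Hydride reduction of the carboxylic acid to the primary alcohol.

**Step 13**
Reactants: 18 [2-(trimethylsilyl)furan-3-yl]methanol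
Product: 19 3-(chloromethyl)-2-(trimethylsilyl)furan
Conditions: PPh3, CCl4, CH2Cl2, 0 → 25 °C
Reagents that add atoms: tetrachloromethane, ClC(Cl)(Cl)Cl
Why: Appel chlorination under neutral conditions spares the acid-sensitive silylfuran.

**Step 14**
Reactants: 19 3-(chloromethyl)-2-(trimethylsilyl)furan; 15 9α,11-epoxide
Product: 21 9α-hydroxy silylfuran, via furylmethylmagnesium chloride 20 (not isolated)
Conditions: 19 (2.5 equiv), Mg, THF, 0 °C; then CuI (10 mol %), 15, THF, −30 → 0 °C; aq. NH4Cl
Reagents that add atoms: none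
Why: Copper-catalysed SN2 opening of the 1,1-disubstituted epoxide by the Grignard reagent at the methylene terminus forms C11–C12 and leaves the 9α C–O bond untouched; the 2-silyl group blocks reaction through the furan ring.

**Step 15**
Reactants: 21 9α-hydroxy silylfuran
Product: 22 γ-hydroxybutenolide
Conditions: O2, visible light, tetraphenylporphyrin (cat.), CH2Cl2, −78 °C; then H2O
Reagents that add atoms: oxygen, O=O
Why: Singlet-oxygen [4+2] cycloaddition to the furan followed by silyl migration in the endoperoxide (silyl-directed furan photooxygenation) makes the silyl-bearing carbon C16 the lactone carbonyl.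

**Step 16**
Reactants: 22 γ-hydroxybutenolide
Product: 23 spiro lactol
Conditions: DBU (0.3 equiv), MeCN, 0 → 25 °C
Reagents that add atoms: none
Why: Base opens the hydroxybutenolide to the (Z)-4-oxo-2-enoate and the 9α-alkoxide adds 5-exo-trig to C13, β to the aldehyde (intramolecular oxa-Michael addition), before reclosure to the lactol; the addition is reversible, and the 13S epimer, with the flat lactone carbonyl rather than the C14 methylene on the side of quaternary C10, is the expected (not assured) thermodynamic product.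

**Step 17**
Reactants: 23 spiro lactol
Product: 25 target, via keto lactol 24 (not isolated)
Conditions: 1 M HCl, THF, 25 °C; then NaBH4, MeOH, −20 → 0 °C; 1 M HCl to pH 2
Reagents that add atoms: water, O
Why: Acetal hydrolysis frees the C6 ketone, and borohydride carbonyl reduction attacks C6 from the open α-face (the β-face is covered by the C20 methylene and the C19 lactone) to give the axial 6β-alcohol; the ring-opened aldehyde of the lactol is reduced at the same time and lactonizes on acidification. Kept cold and short to avoid acyl migration to the 19,6-lactone.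

## Compound list

1 | (S)-(+)-carvone, (5S)-2-methyl-5-(prop-1-en-2-yl)cyclohex-2-en-1-one | CC1=CC[C@H](C(C)=C)CC1=O | starting material
2 | (5S,6R)-6-(3-chloropropyl)-2-methyl-5-(prop-1-en-2-yl)cyclohex-2-en-1-one (chain trans to isopropenyl) | CC1=CC[C@H](C(C)=C)[C@@H](CCCCl)C1=O | intermediate
3 | lithium [(1S,6R)-1-(3-chloropropyl)-3-methyl-2-oxo-6-(prop-1-en-2-yl)cyclohex-3-en-1-yl]methanolate | CC1=CC[C@H](C(C)=C)[C@@](CCCCl)(C[O-])C1=O.[Li+] | intermediate (not isolated)
4 | [(1S,6R)-1-(3-chloropropyl)-3-methyl-2-oxo-6-(prop-1-en-2-yl)cyclohex-3-en-1-yl]methyl propanoate (acyloxymethyl trans to isopropenyl) | CC1=CC[C@H](C(C)=C)[C@@](CCCCl)(COC(=O)CC)C1=O | intermediate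
5 | [(1S,6S)-1-(3-chloropropyl)-6-(1-hydroperoxy-1-methoxyethyl)-3-methyl-2-oxocyclohex-3-en-1-yl]methyl propanoate (mixture at the peroxy carbon) | CC1=CC[C@H](C(C)(OC)OO)[C@@](CCCCl)(COC(=O)CC)C1=O | intermediate (not isolated)
6 | [(1R,6S)-6-acetoxy-1-(3-chloropropyl)-3-methyl-2-oxocyclohex-3-en-1-yl]methyl propanoate | CC1=CC[C@H](OC(C)=O)[C@@](CCCCl)(COC(=O)CC)C1=O | intermediate
7 | (S)-[1-(3-chloropropyl)-3-methyl-2-oxocyclohexa-3,5-dien-1-yl]methyl propanoate | CC1=CC=C[C@@](CCCCl)(COC(=O)CC)C1=O | intermediate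
8 | potassium (4aS,8aS)-8a-(3-chloropropyl)-4,7-dimethyl-3-oxo-1,4,4a,8a-tetrahydro-3H-isochromen-8-olate (C4 epimers) | CC1=C([O-])[C@]2(CCCCl)COC(=O)C(C)[C@@H]2C=C1.[K+] | intermediate (not isolated)
9 | (4aS,8aS)-8-[(tert-butyldimethylsilyl)oxy]-8a-(3-chloropropyl)-4,7-dimethyl-1,4,4a,8a-tetrahydro-3H-isochromen-3-one (cis-fused, C4 epimers) | CC1=C(O[Si](C)(C)C(C)(C)C)[C@]2(CCCCl)COC(=O)C(C)[C@@H]2C=C1 | intermediate
10 | (4S,5R,10S)-9-[(tert-butyldimethylsilyl)oxy]-11,12,13,14,15,16-hexanorlabda-6,8-dien-19,20-olide | CC1=C(O[Si](C)(C)C(C)(C)C)[C@]23CCC[C@](C)(C(=O)OC2)[C@@H]3C=C1 | intermediate (not isolated)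
11 | (4S,5R,10S)-9-oxo-11,12,13,14,15,16-hexanorlabd-7-en-19,20-olide (4α-methyl, 5α-H, lactone on the β-face) | CC1=CC[C@@H]2[C@]3(CCC[C@]2(C)C(=O)OC3)C1=O | intermediate
12 | (4S,5R,10S)-6,9-dioxo-11,12,13,14,15,16-hexanorlabd-7-en-19,20-olide | CC1=CC(=O)[C@@H]2[C@]3(CCC[C@]2(C)C(=O)OC3)C1=O | intermediate
13 | (4S,5R,8R,10S)-6,9-dioxo-11,12,13,14,15,16-hexanorlabdan-19,20-olide (8α-methyl) | C[C@@H]1CC(=O)[C@@H]2[C@]3(CCC[C@]2(C)C(=O)OC3)C1=O | intermediate
14 | (4S,5R,8R,10S)-6,6-(ethylenedioxy)-9-oxo-11,12,13,14,15,16-hexanorlabdan-19,20-olide | C[C@@H]1CC2(OCCO2)[C@@H]3[C@]4(CCC[C@]3(C)C(=O)OC4)C1=O | intermediate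
15 | (4S,5R,8R,9R,10S)-9,11-epoxy-6,6-(ethylenedioxy)-12,13,14,15,16-pentanorlabdan-19,20-olide (epoxide oxygen 9α) | C[C@@H]1CC2(OCCO2)[C@@H]3[C@]4(CCC[C@]3(C)C(=O)OC4)[C@@]15CO5 | intermediate
16 | furan-3-carboxylic acid | OC(=O)c1ccoc1 | starting material
17 | 2-(trimethylsilyl)furan-3-carboxylic acid | C[Si](C)(C)c1occc1C(=O)O | intermediate
18 | [2-(trimethylsilyl)furan-3-yl]methanol | C[Si](C)(C)c1occc1CO | intermediate
19 | 3-(chloromethyl)-2-(trimethylsilyl)furan | C[Si](C)(C)c1occc1CCl | intermediate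
20 | {[2-(trimethylsilyl)furan-3-yl]methyl}magnesium chloride | C[Si](C)(C)c1occc1C[Mg]Cl | intermediate (not isolated)
21 | (4S,5R,8R,9R,10S)-15,16-epoxy-6,6-(ethylenedioxy)-9-hydroxy-16-(trimethylsilyl)labda-13(16),14-dien-19,20-olide (9α-OH) | C[C@@H]1CC2(OCCO2)[C@@H]3[C@]4(CCC[C@]3(C)C(=O)OC4)[C@@]1(O)CCc1ccoc1[Si](C)(C)C | intermediate
22 | (4S,5R,8R,9R,10S)-6,6-(ethylenedioxy)-9,15-dihydroxylabd-13-ene-19,20:16,15-diolide (C15 epimers) | C[C@@H]1CC2(OCCO2)[C@@H]3[C@]4(CCC[C@]3(C)C(=O)OC4)[C@@]1(O)CCC1=CC(O)OC1=O | intermediate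
23 | (4S,5R,8R,9R,10S,13S)-9,13-epoxy-6,6-(ethylenedioxy)-15-hydroxylabdane-19,20:16,15-diolide (C15 epimers) | C[C@@H]1CC2(OCCO2)[C@@H]3[C@]4(CCC[C@]3(C)C(=O)OC4)[C@@]15CC[C@@]6(CC(O)OC6=O)O5 | intermediate
24 | (4S,5R,8R,9R,10S,13S)-9,13-epoxy-15-hydroxy-6-oxolabdane-19,20:16,15-diolide (C15 epimers) | C[C@@H]1CC(=O)[C@@H]2[C@]3(CCC[C@]2(C)C(=O)OC3)[C@@]14CC[C@@]5(CC(O)OC5=O)O4 | intermediate (not isolated)
25 | (4S,5R,6R,8R,9R,10S,13S)-9,13-epoxy-6-hydroxylabdane-19,20:16,15-diolide (6β-OH), CNP0393616.1 | C[C@@H]1C[C@@H](O)[C@@H]2[C@]3(CCC[C@]2(C)C(=O)OC3)[C@@]12CC[C@@]1(CCOC1=O)O2 | target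

## Step count and risks

Total step count: 17 (steps 1–10 core, 11–13 furan fragment, 14–17 union and end game).
Longest linear sequence: 14 steps (1–10 and 14–17), i.e. 14/17 of the total; only the three-step furan fragment runs in parallel.

Steps most likely to fail:

**Step 5 (ester-enolate 1,6-Michael addition).** It may be overrun by 1,2-addition to the dienone carbonyl or by dimerization of 7. Fallback: change the donor to a malonate-type carbon acid and close ring A by dealkoxycarbonylative alkylation; it sets out from 2 and returns at 11. Compound 2 is enolized (LiN(iPr)2), hydroxymethylated (CH2O) and acylated with methyl 3-chloro-2-methyl-3-oxopropanoate to give the methylmalonate ester F1. Ozonolysis and Criegee rearrangement give the acetate F2. DBU eliminates acetic acid to the dienone F3, and Cs2CO3 in MeCN lets the soft malonate anion add 1,6 to give the bicyclic lactone keto ester F4 (either C4 epimer serves). LiI in dry 2,4,6-collidine at 130 °C (Krapcho-type) demethylates and decarboxylates F4, and the lactone enolate so released alkylates the chloropropyl chain in the same flask to give 11.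

**Step 10 (sulfoxonium epoxidation of the flanked C9 ketone).** The ylide may not add, or the wrong epoxide may form. Fallback: olefination then peracid epoxidation; it sets out from 14 and returns at 15. Wittig methylenation (Ph3PCH3Br, KOtBu, toluene, 90 °C) gives the exocyclic alkene F5; mCPBA, NaHCO3, CH2Cl2, 0 °C epoxidizes the α-face, anti to the axial C20 methylene, to give 15.

**Step 16 (C13 configuration in the oxa-Michael addition).** Substrate control may favour the 13R spiro centre. Fallback: set C13 under catalyst control on the ester aldehyde; it sets out from 22 and returns at 25. Me3SiCHN2 in MeOH–toluene gives the (Z)-4-oxo enoate methyl ester F6. A diphenylprolinol trimethylsilyl ether (20 mol %) with benzoic acid in toluene effects the 5-exo oxa-Michael addition through the iminium ion, the catalyst enantiomer chosen to give the 13S spiro ether F7. NaBH4 then acid gives the γ-lactone F8; 1 M HCl in THF removes the ketal to give the ketone F9; NaBH4 at −20 °C reduces C6 from the α-face to give 25.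

## Further compounds

F1 | step 5 | [(1S,6R)-1-(3-chloropropyl)-3-methyl-2-oxo-6-(prop-1-en-2-yl)cyclohex-3-en-1-yl]methyl methyl 2-methylpropanedioate | CC1=CC[C@H](C(C)=C)[C@@](CCCCl)(COC(=O)C(C)C(=O)OC)C1=O
F2 | step 5 | [(1R,6S)-6-acetoxy-1-(3-chloropropyl)-3-methyl-2-oxocyclohex-3-en-1-yl]methyl methyl 2-methylpropanedioate | CC1=CC[C@H](OC(C)=O)[C@@](CCCCl)(COC(=O)C(C)C(=O)OC)C1=O
F3 | step 5 | (S)-[1-(3-chloropropyl)-3-methyl-2-oxocyclohexa-3,5-dien-1-yl]methyl methyl 2-methylpropanedioate | CC1=CC=C[C@@](CCCCl)(COC(=O)C(C)C(=O)OC)C1=O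
F4 | step 5 | methyl (4aR,8aS)-8a-(3-chloropropyl)-4,7-dimethyl-3,8-dioxo-3,4,4a,5,8,8a-hexahydro-1H-isochromene-4-carboxylate (cis-fused, C4 epimers) | CC1=CC[C@@H]2[C@@](CCCCl)(COC(=O)C2(C)C(=O)OC)C1=O
F5 | step 10 | (4S,5R,8R,10R)-6,6-(ethylenedioxy)-12,13,14,15,16-pentanorlabd-9(11)-en-19,20-olide | C[C@@H]1CC2(OCCO2)[C@@H]3[C@]4(CCC[C@]3(C)C(=O)OC4)C1=C
F6 | step 16 | methyl (13Z,4S,5R,8R,9R,10S)-6,6-(ethylenedioxy)-9-hydroxy-15-oxo-19,20-olidolabd-13-en-16-oate | C[C@@H]1CC2(OCCO2)[C@@H]3[C@]4(CCC[C@]3(C)C(=O)OC4)[C@@]1(O)CC/C(C(=O)OC)=C/C=O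
F7 | step 16 | methyl (4S,5R,8R,9R,10S,13S)-9,13-epoxy-6,6-(ethylenedioxy)-15-oxo-19,20-olidolabdan-16-oate | C[C@@H]1CC2(OCCO2)[C@@H]3[C@]4(CCC[C@]3(C)C(=O)OC4)[C@@]15CC[C@](CC=O)(C(=O)OC)O5
F8 | step 16 | (4S,5R,8R,9R,10S,13S)-9,13-epoxy-6,6-(ethylenedioxy)labdane-19,20:16,15-diolide | C[C@@H]1CC2(OCCO2)[C@@H]3[C@]4(CCC[C@]3(C)C(=O)OC4)[C@@]15CC[C@@]6(CCOC6=O)O5
F9 | step 16 | (4S,5R,8R,9R,10S,13S)-9,13-epoxy-6-oxolabdane-19,20:16,15-diolide | C[C@@H]1CC(=O)[C@@H]2[C@]3(CCC[C@]2(C)C(=O)OC3)[C@@]14CC[C@@]5(CCOC5=O)O4
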